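Before stopping the flask at 15 h, decide on the fraction of substrate left, x, and not on the product made.

| flask | substrate | partner | remark | time |
|---|---|---|---|---|
| Tuesday's | 10 mM | 0.45 equiv | run made earlier |  |
| Sunday's | 10 mM | 0.68 equiv | run made earlier |  |
| Monday's | 5 mM | 0.90 equiv | run made earlier |  |
| flask | 10 mM | 0.900 equiv |  | 15 h |

- Tuesday's (time / h: substrate / %, mono adduct / %): 1.00: 96.7, 3.4; 3.00: 90.8, 7.9; 5.00: 87.3, 11.5; 8.00: 82.9, 14.6; 12.0: 79.4, 16.7; 15.0: 77.4, 19.0
- Sunday's (time / h: substrate / %, mono adduct / %): 1.00: 94.8, 4.9; 3.00: 87.7, 11.3; 5.00: 81.7, 15.9; 8.00: 76.0, 19.0; 12.0: 71.0, 21.7; 15.0: 70.3, 23.4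
- Monday's (time / h: substrate / %, mono adduct / %): 1.33: 96.2, 4.0; 4.00: 89.1, 10.7; 8.00: 82.4, 15.7; 10.0: 77.5, 18.3; 15.0: 72.5, 20.4

(each reading ± 0.5 percentage points)

- the numbers in the tables scatter with a standard deviation of 0.5 percentage points
- a reading or a percentage of mono adduct counts all its forms, free or not

- the substrate standing at 15 h, as a percentage of the substrate charged
- the mono adduct standing at 15 h, as a percentage of the substrate charged
- the double product standing at 15 h, as a percentage of the substrate charged

Why x? Suppose partner adds to substrate to give mono adduct, and to mono adduct to give double product, both steps first order in c(partner) and in what it adds to. Dividing one rate by the other cancels c(partner), whatever else happens to it. With s as the second rate constant over the first, the mono adduct fraction m is x minus x to the power s, divided by s less one. Double product is the rest of the balance.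

And s? Write L = −ln x. At moderate L, the rule expands to: s less one is about twice (one minus m/(xL)), divided by L. The last readings give L of 0.256 on Tuesday's run, 0.352 on Sunday's and 0.322 on Monday's. These give s of 1.33, 1.31 and 1.78. I carry their mean, 1.47, as a reading of the selectivity factor.

And x in the flask? Tuesday's and Sunday's runs share the flask's substrate charge and time, and between these two runs L grows as the equivalents to the power 0.772. At 0.900 equiv, that gives L = 0.438. My reckoning for the flask is therefore substrate 64.6 %, mono adduct 25.5 % and double product 9.92 %.

The weak spot? Monday's s stands apart from the others. Between Sunday's s and Monday's s, m at this x runs from 26.4 % down to 23.9 %.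

The forecast, holding that “mono adduct seems to inhibit”, gives 65.5 %, 25.3 % and 9.2 %, with more substrate and less double product than mine.

The flask gives substrate 63.9 %, mono adduct 25.3 % and double product 10.8 %.

    partner + mono adduct → double product (k = 0.206 L mol⁻¹ min⁻¹)
    substrate + partner → mono adduct (k = 0.132 L mol⁻¹ min⁻¹)
    2 partner → homo dimer (k = 0.0873 L mol⁻¹ min⁻¹)
    crystals ⇌ mono adduct, rate k4*(cs4 - [mono adduct]) while solid is left; crystals form when [mono adduct] > cs4 (solubility = 4.50 mM, k = 0.00757 min⁻¹)

At the flask's x of 63.9 %, the rule with s = 1.47 gives 25.8 % of mono adduct, against the 25.3 % that stands there. A neighbouring flask charged with 3.60 equiv of partner, everything else as in the recipe, reaches x = 32.8 % at 15 h. At that x, the same rule with the same s gives 28.5 % of mono adduct and 38.7 % of double product. That neighbouring flask holds 27.2 % of mono adduct and 40.0 % of double product.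

The earlier runs and the new flask were generated by integration from invented constants, noise included.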